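A direct plan would join ring A to ring B by a B-alkyl Suzuki coupling to give the bibenzyl phenol A1, and would make the diaryl ether by SNAr of A1 on a para-fluorobenzaldehyde (aldehyde A2).
It would then methylenate A2 to the styrene A3 and attach ring D by a ruthenium-catalysed, carboxylate-directed ortho C–H alkylation of A3 with the O-benzylated salicylic acid A4; hydrogenolysis of the resulting bis-benzyl acid A5 would give the target.
Its weakest step would be this hydroarylation of a styrene by a free benzoic acid: the pairing has no close precedent, linear against branched addition and protodecarboxylation would be left to chance, and it would be run at the point of convergence on the most precious material.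
The second weakness would be the benzylation and saponification that serve only to prepare A4 from a bought salicylate: two steps without a new skeletal bond.
The third would be the Wittig methylenation, which only changes the formyl group that activated the SNAr into the alkene needed for the C–H step.
No stereocentre or ring closure would be at risk; the plan would stand or fall with the regiochemistry of one unproven bond formation.

**Plan of the new route**
The retrosynthesis cuts first the ring B–CH2 bond, then the ring B–O bond, and finally ring D itself at C1–C6 and C2–C3, which leaves an enone and dimethyl malonate.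
Feature used: ring D has oxygen on C2 and C4 (meta), the carboxyl on C1 and the side chain on C6, so C3–C4–C5–C6 map onto CH3–CO–CH=CH–R, and C1, C2 and the carboxyl map onto a malonate.
Order of rings: ring C is bought (4-iodophenol), ring D is built on its side chain from open-chain carbons, ring B is then attached through oxygen, and ring A last through the ethylene bridge.
Aromatisation in methanol should etherify only O4, because O2 is locked in the hydrogen bond to the ester, so the OH/OMe pattern and the carboxyl come from the ring construction itself.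
Hence no C–H activation, no protection–deprotection pair and no one-carbon detour occur; the ring-forming step is run early on cheap material and the only non-constructive step is the final ester hydrolysis.

Key step: step 3

Remark on the chemistry: 7 and 8 are expected as racemates (8 as a mixture of C1/C6 diastereomers, drawn as one enol tautomer); this is immaterial because both centres become aromatic carbons in step 4. Compounds 1, 2, 4, 6, 10 and 12 are taken as commercial.

**Route**

Step 1
Reactants: 1 4-iodophenol; 2 prop-2-en-1-ol (allyl alcohol)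
Product: 3 3-(4-hydroxyphenyl)propanal
Conditions: 2 (1.5 equiv), Pd(OAc)2 (2 mol%), Bu4NCl (1.0 equiv), NaHCO3 (2.5 equiv), DMF, 45 °C
Reagents that add atoms: none
Why: Mizoroki–Heck arylation of allyl alcohol under ligand-free phase-transfer conditions, in which the aryl–palladium species adds to the terminal alkene carbon and β-hydride elimination toward the carbinol carbon gives the enol and hence the 3-arylpropanal, while the mild hydrogencarbonate base leaves the phenol largely un-ionised; no stereocentre is formed.

Step 2
Reactants: 3 3-(4-hydroxyphenyl)propanal; 4 1-(triphenyl-λ5-phosphanylidene)propan-2-one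
Product: 5 (3E)-6-(4-hydroxyphenyl)hex-3-en-2-one
Conditions: 4 (1.2 equiv), CH2Cl2, rt to 40 °C
Reagents that add atoms: none
Why: Wittig olefination with a stabilised acyl ylide, which is too weakly basic to deprotonate the phenol and should give the (E)-enone, the alkene geometry being of no consequence because both alkene carbons lose it in step 3.

Step 3
Reactants: 5 (3E)-6-(4-hydroxyphenyl)hex-3-en-2-one; 6 dimethyl malonate
Product: 8 methyl 2-hydroxy-6-[2-(4-hydroxyphenyl)ethyl]-4-oxocyclohex-2-ene-1-carboxylate, via Michael adduct 7 (not isolated)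
Conditions: 6 (1.2 equiv), NaOMe (2.5 equiv), MeOH, reflux; then 1 M HCl to pH 2 at 0 °C
Reagents that add atoms: none
Why: The malonate anion adds in the 1,4 sense to enone 5 (Michael addition, bond C1–C6 of ring D) to give 7, whose methyl-ketone enolate then attacks one ester carbonyl and expels methoxide (Claisen condensation of the Dieckmann type, bond C2–C3). The closest known reaction type is the Michael–Claisen annulation of enones with malonates to 5-substituted cyclohexane-1,3-diones and 6-alkyl dihydroresorcylates, which is established for enones carrying a 2-arylethyl group. Ring D closes in the 6-(enolendo)-exo-trig mode; the alternative closures (the other ketone enolate on an ester, or the malonate carbon on the ketone) would give four-membered rings and do not compete. The two new stereocentres C1 and C6 are not controlled and need not be, since C1 epimerises under the conditions (trans expected) and both become aromatic carbons in step 4. The selectivity needed is 1,4- over 1,2-addition, which the soft, reversibly adding malonate secures, and the equilibria are drawn to the product by irreversible deprotonation of the acidic vinylogous acid 8. The phenol is merely carried as its phenoxide, which is why 2.5 equiv of base are used.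

Step 4
Reactants: 8 methyl 2-hydroxy-6-[2-(4-hydroxyphenyl)ethyl]-4-oxocyclohex-2-ene-1-carboxylate
Product: 9 methyl 2-hydroxy-6-[2-(4-hydroxyphenyl)ethyl]-4-methoxybenzoate
Conditions: I2 (1.5 equiv), MeOH, reflux; then aq. Na2S2O3
Reagents that add atoms: methanol, CO
Why: Iodine–methanol oxidative aromatisation of a 2-hydroxy-4-oxocyclohexenecarboxylate, closely precedented for 6-alkyl and 6-(2-arylethyl) members of this class: the hydrogen iodide formed turns the C4 carbonyl into its methyl enol ether while the C2 enol stays locked in the hydrogen bond to the ester, and iodination–dehydroiodination then removes two hydrogens, so that both stereocentres of 8 disappear and the OH/OMe pattern of ring D is set without a protecting group.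

Step 5
Reactants: 9 methyl 2-hydroxy-6-[2-(4-hydroxyphenyl)ethyl]-4-methoxybenzoate; 10 (3-bromo-5-methoxyphenyl)boronic acid
Product: 11 methyl 6-{2-[4-(3-bromo-5-methoxyphenoxy)phenyl]ethyl}-2-hydroxy-4-methoxybenzoate
Conditions: 10 (2.0 equiv), Cu(OAc)2 (1.0 equiv, returned to divalent copper by air), pyridine (5 equiv), 4 Å molecular sieves, CH2Cl2, dry air, rt
Reagents that add atoms: none
Why: Chan–Lam oxidative O-arylation at room temperature, in which the free ring C phenol binds divalent copper and is arylated after transmetalation from boron and reductive elimination from trivalent copper, whereas the ring D hydroxyl is hydrogen-bonded to and flanked by the ester and should stay out, and the aryl bromide is inert to copper under these conditions; no stereocentre is formed.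

Step 6
Reactants: 11 methyl 6-{2-[4-(3-bromo-5-methoxyphenoxy)phenyl]ethyl}-2-hydroxy-4-methoxybenzoate; 12 4-ethenylphenyl acetate (4-acetoxystyrene)
Product: 15 methyl 2-hydroxy-6-[2-(4-{3-[2-(4-hydroxyphenyl)ethyl]-5-methoxyphenoxy}phenyl)ethyl]-4-methoxybenzoate, via alkylborane 13 (not isolated), via aryl acetate 14 (not isolated)
Conditions: 12 (1.6 equiv), 9-BBN (0.5 M in THF, 1.5 equiv), 0 °C to rt; then 11, Pd(dppf)Cl2 (5 mol%), 3 M aq. K3PO4 (4 equiv), DMF, 60 °C; then MeOH, 1 M aq. NaOH (3 equiv), rt, 30 min; aq. NH4Cl
Reagents that add atoms: 9-borabicyclo[3.3.1]nonane (9-BBN), B1C2CCCC1CCC2 (its boron cage is carried in 13 only; only its hydrogen remains in 15)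
Why: Anti-Markovnikov hydroboration of the styrene by 9-BBN followed by B-alkyl Suzuki–Miyaura coupling of the primary alkylborane with the aryl bromide at zerovalent palladium formed from Pd(dppf)Cl2, the chelated phenol being carried as its phenoxide, after which brief cold hydroxide removes the acetyl group (part of it already lost to the aqueous phosphate) but not the hindered, doubly ortho-substituted methyl ester, so that one neutral product can be purified; no stereocentre is formed.

Step 7
Reactants: 15 methyl 2-hydroxy-6-[2-(4-{3-[2-(4-hydroxyphenyl)ethyl]-5-methoxyphenoxy}phenyl)ethyl]-4-methoxybenzoate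
Product: 16 2-hydroxy-6-[2-(4-{3-[2-(4-hydroxyphenyl)ethyl]-5-methoxyphenoxy}phenyl)ethyl]-4-methoxybenzoic acid (CNP0188714.0)
Conditions: KOH (10 equiv), DMSO/H2O 4:1 (degassed), 80 °C, Ar; then 1 M HCl to pH 2–3 at 0 °C; concentrate below 30 °C
Reagents that add atoms: potassium hydroxide, [K+].[OH-]
Why: Saponification of the hindered methyl salicylate with excess hot hydroxide (acyl–oxygen cleavage), a transformation known for 6-(2-arylethyl)-2-hydroxy-4-methoxybenzoates, in which the product is held as its carboxylate–phenoxide salt that should not decarboxylate and is released only by cold acidification; the product is achiral.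

**Compound list**
1 | 4-iodophenol | Oc1ccc(I)cc1 | starting material
2 | prop-2-en-1-ol (allyl alcohol) | C=CCO | starting material
3 | 3-(4-hydroxyphenyl)propanal | O=CCCc1ccc(O)cc1 | intermediate
4 | 1-(triphenyl-λ5-phosphanylidene)propan-2-one | CC(=O)C=P(c1ccccc1)(c1ccccc1)c1ccccc1 | starting material
5 | (3E)-6-(4-hydroxyphenyl)hex-3-en-2-one | CC(=O)/C=C/CCc1ccc(O)cc1 | intermediate
6 | dimethyl malonate | COC(=O)CC(=O)OC | starting material
7 | dimethyl 2-[1-(4-hydroxyphenyl)-5-oxohexan-3-yl]propanedioate (racemic) | COC(=O)C(C(=O)OC)C(CCc1ccc(O)cc1)CC(C)=O | intermediate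
8 | methyl 2-hydroxy-6-[2-(4-hydroxyphenyl)ethyl]-4-oxocyclohex-2-ene-1-carboxylate (racemic, C1/C6 diastereomers, trans expected to prevail) | COC(=O)C1C(O)=CC(=O)CC1CCc1ccc(O)cc1 | intermediate
9 | methyl 2-hydroxy-6-[2-(4-hydroxyphenyl)ethyl]-4-methoxybenzoate | COC(=O)c1c(O)cc(OC)cc1CCc1ccc(O)cc1 | intermediate
10 | (3-bromo-5-methoxyphenyl)boronic acid | COc1cc(Br)cc(B(O)O)c1 | starting material
11 | methyl 6-{2-[4-(3-bromo-5-methoxyphenoxy)phenyl]ethyl}-2-hydroxy-4-methoxybenzoate | COC(=O)c1c(O)cc(OC)cc1CCc1ccc(Oc2cc(Br)cc(OC)c2)cc1 | intermediate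
12 | 4-ethenylphenyl acetate (4-acetoxystyrene) | CC(=O)Oc1ccc(C=C)cc1 | starting material
13 | 4-[2-(9-borabicyclo[3.3.1]nonan-9-yl)ethyl]phenyl acetate | CC(=O)Oc1ccc(CCB2C3CCCC2CCC3)cc1 | intermediate
14 | methyl 6-{2-[4-(3-{2-[4-(acetyloxy)phenyl]ethyl}-5-methoxyphenoxy)phenyl]ethyl}-2-hydroxy-4-methoxybenzoate | COC(=O)c1c(O)cc(OC)cc1CCc1ccc(Oc2cc(CCc3ccc(OC(C)=O)cc3)cc(OC)c2)cc1 | intermediate
15 | methyl 2-hydroxy-6-[2-(4-{3-[2-(4-hydroxyphenyl)ethyl]-5-methoxyphenoxy}phenyl)ethyl]-4-methoxybenzoate | COC(=O)c1c(O)cc(OC)cc1CCc1ccc(Oc2cc(CCc3ccc(O)cc3)cc(OC)c2)cc1 | intermediate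
16 | 2-hydroxy-6-[2-(4-{3-[2-(4-hydroxyphenyl)ethyl]-5-methoxyphenoxy}phenyl)ethyl]-4-methoxybenzoic acid (achiral) | COc1cc(CCc2ccc(O)cc2)cc(Oc2ccc(CCc3cc(OC)cc(O)c3C(=O)O)cc2)c1 | target

**Count and risks**
Total steps: 7. Longest linear sequence: 7 (steps 1 to 7; compounds 4, 6, 10 and 12 are bought).

The three steps most likely to fail, each with a fallback:

Step 4. The free phenol ring could be iodinated, or etherification could take place at the wrong enol oxygen or not at all, in competition with the dehydrogenation. The fallback separates the two events. Setting out from 8, dehydrogenation over 10% Pd/C in refluxing mesitylene under an argon sweep should give methyl 2,4-dihydroxy-6-[2-(4-hydroxyphenyl)ethyl]benzoate F1. MeI (1.1 equiv) with KHCO3 in DMF at 40 °C should then methylate only the most acidic hydroxyl (O4, para to the ester; O2 is chelated and the ring C phenol is markedly less acidic), which returns to the route at 9.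

Step 5. Copper could be sequestered by the salicylate chelate of 9, so that arylation of the ring C phenol stalls or strays to the wrong hydroxyl. The fallback changes the order so that the ether is made before ring D exists. Setting out from 5, Chan–Lam arylation with 10 under the conditions of step 5 should give (3E)-6-[4-(3-bromo-5-methoxyphenoxy)phenyl]hex-3-en-2-one F2, which has one hydroxyl and no chelating group. Annulation of F2 with 6 and NaOMe in refluxing MeOH should pass through dimethyl 2-{1-[4-(3-bromo-5-methoxyphenoxy)phenyl]-5-oxohexan-3-yl}propanedioate F3 to methyl 6-{2-[4-(3-bromo-5-methoxyphenoxy)phenyl]ethyl}-2-hydroxy-4-oxocyclohex-2-ene-1-carboxylate F4. Iodine in refluxing methanol should then give 11, where the route is rejoined.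

Step 6. The borane could reduce the acetate, and the alkyl group could be lost by protodeboronation or β-hydride elimination, or 11 by hydrodebromination, before the sp3–sp2 bond forms. The fallback makes the bridge at the sp2 level. Setting out from 11, Mizoroki–Heck coupling with 12 (Pd(OAc)2, P(o-tolyl)3, NaHCO3, Bu4NBr, DMF, 100 °C) should give methyl 6-{2-[4-(3-{(E)-2-[4-(acetyloxy)phenyl]ethenyl}-5-methoxyphenoxy)phenyl]ethyl}-2-hydroxy-4-methoxybenzoate F5. Hydrogenation (H2, 10% Pd/C, EtOAc, rt) should saturate the alkene and return to the route at 14, which is deacetylated to 15 as in step 6.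

**Further compounds**
F1 | step 4 | methyl 2,4-dihydroxy-6-[2-(4-hydroxyphenyl)ethyl]benzoate | COC(=O)c1c(O)cc(O)cc1CCc1ccc(O)cc1
F2 | step 5 | (3E)-6-[4-(3-bromo-5-methoxyphenoxy)phenyl]hex-3-en-2-one | CC(=O)/C=C/CCc1ccc(Oc2cc(Br)cc(OC)c2)cc1
F3 | step 5 | dimethyl 2-{1-[4-(3-bromo-5-methoxyphenoxy)phenyl]-5-oxohexan-3-yl}propanedioate (racemic) | COC(=O)C(C(=O)OC)C(CCc1ccc(Oc2cc(Br)cc(OC)c2)cc1)CC(C)=O
F4 | step 5 | methyl 6-{2-[4-(3-bromo-5-methoxyphenoxy)phenyl]ethyl}-2-hydroxy-4-oxocyclohex-2-ene-1-carboxylate (racemic) | COC(=O)C1C(O)=CC(=O)CC1CCc1ccc(Oc2cc(Br)cc(OC)c2)cc1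
F5 | step 6 | methyl 6-{2-[4-(3-{(E)-2-[4-(acetyloxy)phenyl]ethenyl}-5-methoxyphenoxy)phenyl]ethyl}-2-hydroxy-4-methoxybenzoate | COC(=O)c1c(O)cc(OC)cc1CCc1ccc(Oc2cc(/C=C/c3ccc(OC(C)=O)cc3)cc(OC)c2)cc1
A1 | direct plan | 3-{2-[4-(benzyloxy)phenyl]ethyl}-5-methoxyphenol | COc1cc(O)cc(CCc2ccc(OCc3ccccc3)cc2)c1
A2 | direct plan | 4-(3-{2-[4-(benzyloxy)phenyl]ethyl}-5-methoxyphenoxy)benzaldehyde | COc1cc(CCc2ccc(OCc3ccccc3)cc2)cc(Oc2ccc(C=O)cc2)c1
A3 | direct plan | 1-{2-[4-(benzyloxy)phenyl]ethyl}-3-(4-ethenylphenoxy)-5-methoxybenzene | COc1cc(CCc2ccc(OCc3ccccc3)cc2)cc(Oc2ccc(C=C)cc2)c1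
A4 | direct plan | 2-(benzyloxy)-4-methoxybenzoic acid | OC(=O)c1ccc(OC)cc1OCc1ccccc1
A5 | direct plan | 2-(benzyloxy)-6-{2-[4-(3-{2-[4-(benzyloxy)phenyl]ethyl}-5-methoxyphenoxy)phenyl]ethyl}-4-methoxybenzoic acid | COc1cc(CCc2ccc(OCc3ccccc3)cc2)cc(Oc2ccc(CCc3cc(OC)cc(OCc4ccccc4)c3C(=O)O)cc2)c1
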